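# Proposed total synthesis of CNP0126363.4 built around a silyl-dithiane linchpin union at C27

## Structural features

The target is a 36-membered macrolactone. The ring holds C1 to C35 and the ester oxygen O35, and C35 carries outside the ring a hexan-2-yl group (C36 with its methyl, then the n-butyl chain C37–C40). The only unsaturation is the (2Z)-3-methyl enoate C1–C3; from C4 to C35 the ring is a saturated chain with nine free secondary hydroxyls at C7, C9, C13, C17, C21, C25, C27, C29 and C33. The eleven stereocentres form clusters: a syn-1,3-diol at C7/C9; three isolated carbinols C13, C17 and C21, each three methylenes from the next; a 1,3,5-triol C25/C27/C29 (25,27-syn, 27,29-anti); and the C33 carbinol, syn-1,3 to the lactone carbinol C35, which stands next to the methyl-bearing C36 (anti). Fragile points are the Z-enoate (isomerisation or γ-deprotonation on activation or in base), the lactone (acyl shift to O33) and every β-hydroxy carbonyl intermediate (retro-aldol, elimination). The real difficulty is twofold. The 1,5-related centres C9/C13/C17/C21/C25 cannot be relayed from one to the next, so each must come from a reagent or from the chiral pool. Nine nearly identical hydroxyls must also be handled so that only O35 is ever acylated. The key step exploits the fact that the carbinol carbon C27 is flanked by two methylenes, C26 and C28, each next to another carbinol (C25, C29). C27 can therefore act as a one-carbon dianion equivalent that opens two terminal epoxides at C26 and C28.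

## Logic of the disconnections

50 ⇒ 49. All O–Si bonds and both acetals are cut last. The reason is that one acid/fluoride-labile protecting-group class can then be removed in a single operation. The demand is a deprotection mild enough for the lactone and the Z-enoate.

49 ⇒ 47 (through 48). The C1–O35 ester bond is cut, the only heteroatom bond in the ring. This turns the 36-membered ring into a linear seco acid. The forward step needs O35 as the only free hydroxyl, high dilution, and an activation that does not isomerise C2=C3.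

47 ⇒ 46 ⇒ 45. The acid and O35 are unmasked in separate steps (ester alkyl–O bond, benzylic C–O bond). Both masks are orthogonal to silyl ethers and acetals. The demand is an oxidative ether cleavage and a hydrolysis that leave the enoate geometry alone.

45 ⇒ 41 + 43 (43 ⇐ 42). The C3–C4 bond is cut, an sp2–sp3 bond next to the trisubstituted alkene. The Z geometry is bought with 43 and transferred with retention, and 41 needs only a terminal alkene as handle (activated as 44). The demand is a hydroboration selective for the one terminal alkene and a coupling faster than β-hydride elimination.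

41 ⇒ 40 ⇒ 39 ⇒ 38. No skeletal bond is cut; the C27 carbinol is traced back to a ketone and then to a dithiane. The C27 configuration is to come from hydride delivery directed by O29-H. This needs O29 free and O25 blocked, which is exactly the pattern of 38.

38 ⇒ 19 + 31 + 34 (34 ⇐ 32). C26–C27 and C27–C28 are cut at the same carbon. This splits the C40 chain into a C23 and a C13 epoxide plus a one-carbon linchpin, with no stereocentre at risk because C25 and C29 arrive finished. The demand is that each epoxide reacts once, at its CH2 terminus, in a fixed order.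

19 ⇒ 18 ⇒ 17. The C4=C5 bond is cut and C5 is traced back to an ester. The terminal alkene is made last because it could not survive the epoxidations used to grow the chain. The demand is a partial reduction and an olefination that tolerate the terminal epoxide.

17 ⇒ 16 ⇒ 15 ⇒ … ⇒ 5 ⇒ 4 ⇒ 3. Three times a C–C bond between an epoxide CH2 and a four-carbon alkenyl unit is cut (C22–C23, C18–C19, C14–C15), and four times an epoxide is traced back to a terminal alkene. The 1,5-spacing equals one epoxide carbon plus a butenyl unit, so one repeated operation sets C13, C17, C21 and C25. The demand is catalyst control in each resolution and tolerance of the tert-butyl ester by the organometallic.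

3 ⇒ 1 (through 2). The C10–C11 bond is cut. 1 supplies C7 and C9 with the syn-acetonide already in place. The demand is substitution at a β-oxygenated primary carbon in the presence of an ester.

31 ⇒ 30 ⇒ 29 ⇒ 28 ⇒ 27 ⇒ 26 ⇒ 25 ⇒ 24. The same homologation logic is used: C31–C32 is cut and two epoxides are traced back to alkenes. O35 is etherified before O33 exists, so the two oxygens of the syn-1,3-diol are differentiated by construction.

24 ⇒ 23 ⇒ 22 ⇒ 21 ⇒ 20. C33–C34 is cut (vinyl onto an epoxide), then the C36–methyl bond (methyl delivered to an epoxy alcohol with inversion), then the epoxide is traced back to an achiral allylic alcohol. One catalytic asymmetric epoxidation thus fixes C35 and C36, and their anti relation is stereospecific. The demand is opening of the epoxy alcohol at the carbon remote from the hydroxymethyl group.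

## Other disconnections considered

Alternative 1: The cut is C11=C12 in the C10–C12 spacer, with the ester O35–C1 already in place. In the forward direction the diene ester A2 would be closed to A1 by the second-generation Grubbs catalyst with loss of ethylene. The new alkene would then be hydrogenated without touching C2=C3.
- In favour: the ester is formed intermolecularly on the hindered O35, so no high-dilution acylation is needed. This is a point on which the alternative is better than the chosen plan. The closure site is far from all stereocentres, the catalyst tolerates every functional group present, and the E/Z outcome is irrelevant.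
- Against: a 36-membered ring without conformational bias invites oligomerisation. The allylic ether at C13 slows metathesis at that alkene. The extra reduction must spare a conjugated trisubstituted alkene and a benzylic ether. The step creates no stereocentre and does nothing for the C25–C29 triol.
- Comparison: on step economy the ring-forming sequences are equal (esterification, metathesis and hydrogenation against ether cleavage, saponification and lactonisation). On mechanism the catalytic, neutral metathesis is gentler than the cryogenic anion chemistry of step 30. On structure the chosen plan solves fragment union and the triol at once, which the alternative does not.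

Alternative 2: The cut is C8–C9 and C13–C14, both carbinols growing from a five-carbon diol. In the forward direction A4 and A5 would react under [Ir(cod)Cl]2 and a chiral bisphosphine by transfer hydrogenation: each terminus is dehydrogenated and allylated to give the C2-symmetric diol A3, the 9,13-anti pair.
- In favour: one catalytic step from commodity chemicals sets two of the 1,5-related centres, and the second allylation should raise the enantiomeric purity. For C9/C13 this is better in step economy than steps 1–3 of the chosen route, which also discard half the material in a resolution.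
- Against: the two allyl termini of A3 are homotopic, whereas the target needs one turned into the C7 carbinol with its allyl group (1,3-syn) and the other extended to C17. A3 covers only C6–C16 and is not a fragment union.
- Comparison: the alternative is complementary rather than competing, since it could feed the synthesis of 19. It is equal to the chosen plan in stereochemical reliability (catalyst control against chiral pool plus resolution). It offers nothing for the C25–C29 region, which step 30 addresses.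

Alternative 3: The cut is C24–C25 and C21–C22, leaving the aldehydes A7 (C25–C40) and A8 (C4–C21) and the three-carbon allenylboronate A9. In the forward direction A9 would be hydroborated with a chiral pinene-derived dialkylborane. The resulting γ-boryl allylborane would add to A7 and the allylboronate so formed to A8, giving the (E)-ene-anti-diol A6.
- In favour: the union itself creates two stereocentres (C21, C25) in one flask. Here it is better than step 30, which creates none. It is equal in convergence, being also a three-component one-pot coupling.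
- Against: two centres depend on reagent control at the moment of coupling, so minor diastereomers would form in a C40 chain where they are hard to remove. The first addition must be complete before A8 is added, or homo-coupled products arise. The new alkene must be hydrogenated, so C4 has to be carried as a pivalate, and the C1–C3 unit then costs extra steps (ester removal, activation of C4). C27 and C29 must already be present in A7.
- Comparison: in the chosen plan every centre near the junction comes from a resolved epoxide or from one directed reduction, and the terminal alkene for the enoate survives the coupling. After coupling, the chosen plan needs three steps to reach the protected triol, while A6 needs hydrogenation, double silylation and the C4 adjustments.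

Key step: step 30

Remarks on the chemistry (assumptions):
- Numbering: C1 is the lactone carbonyl, C35 the lactone carbinol, C40 the end of the butyl chain.
- The configurations of 19, 31 and 38 were compared centre by centre with the target and agree; no structure needed correction.
- Methyl (S)-3-hydroxy-2-methylpropanoate would map onto C36 correctly only if its ester carbon became C35 and its hydroxymethyl carbon C37. C35/C36 are therefore taken from a Sharpless epoxidation instead.
- 1 is assumed to be purchased (it is a bulk statin side-chain building block).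
- (salen)Co(OAc) means [N,N'-bis(3,5-di-tert-butylsalicylidene)-1,2-cyclohexanediaminato]cobalt acetate (trivalent cobalt), made from the divalent cobalt complex, AcOH and air. The (R,R) catalyst is taken to leave the oxirane with R configuration at the ring carbon when the substituent is a CH2 group, and the (S,S) catalyst the S oxirane.

## Route

Step 1
Reactants: 1 tert-butyl 2-[(4R,6S)-6-(hydroxymethyl)-2,2-dimethyl-1,3-dioxan-4-yl]acetate
Product: 3 tert-butyl 2-[(4R,6R)-2,2-dimethyl-6-(pent-4-en-1-yl)-1,3-dioxan-4-yl]acetate, via C10 triflate 2 (not isolated)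
Conditions: Tf2O, 2,6-lutidine, CH2Cl2, -78 °C; then CH2=CHCH2CH2MgBr, CuBr·SMe2 (10 mol%), THF/Et2O, -40 to 0 °C
Reagents that add atoms: but-3-en-1-ylmagnesium bromide, C=CCC[Mg]Br
Why: Copper-catalysed sp3–sp3 cross-coupling of a primary triflate with a Grignard reagent; the triflate is reactive enough for SN2 next to the acetal oxygen at low temperature, where the tert-butyl ester should not be attacked. C7 and C9 come unchanged from 1.

Step 2
Reactants: 3 tert-butyl 2-[(4R,6R)-2,2-dimethyl-6-(pent-4-en-1-yl)-1,3-dioxan-4-yl]acetate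
Product: 4 C13/C14 epoxide of 3 (both C13 epimers)
Conditions: mCPBA, NaHCO3, CH2Cl2, 0 °C to rt
Reagents that add atoms: mCPBA, OOC(=O)c1cccc(Cl)c1
Why: Prilezhaev epoxidation of the only alkene; no facial bias is expected at the remote C13, so both epimers should form and are resolved in step 3.

Step 3
Reactants: 4 C13/C14 epoxide of 3 (both C13 epimers)
Product: 5 tert-butyl 2-[(4R,6R)-2,2-dimethyl-6-{3-[(2R)-oxiran-2-yl]propyl}-1,3-dioxan-4-yl]acetate
Conditions: (R,R)-(salen)Co(OAc) (1 mol%), H2O (0.55 equiv), THF, 0 °C to rt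
Reagents that add atoms: none
Why: Hydrolytic kinetic resolution; the (R,R) catalyst should hydrate the S oxirane much faster and leave the R oxirane, whatever the remote C7/C9 centres. This sets C13; at most half of the material can be carried on.

Step 4
Reactants: 5 tert-butyl 2-[(4R,6R)-2,2-dimethyl-6-{3-[(2R)-oxiran-2-yl]propyl}-1,3-dioxan-4-yl]acetate
Product: 6 tert-butyl 2-[(4R,6R)-6-[(4S)-4-hydroxynon-8-en-1-yl]-2,2-dimethyl-1,3-dioxan-4-yl]acetate
Conditions: CH2=CHCH2CH2MgBr, CuI (10 mol%), THF, -40 to -20 °C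
Reagents that add atoms: but-3-en-1-ylmagnesium bromide, C=CCC[Mg]Br
Why: Copper-catalysed SN2 opening of the terminal epoxide at the unsubstituted C14; the C13–O bond is not touched, so C13 is retained. Low temperature should spare the ester.

Step 5
Reactants: 6 tert-butyl 2-[(4R,6R)-6-[(4S)-4-hydroxynon-8-en-1-yl]-2,2-dimethyl-1,3-dioxan-4-yl]acetate
Product: 7 O13-TBS ether of 6
Conditions: TBSCl, imidazole, DMF, rt
Reagents that add atoms: tert-butyldimethylsilyl chloride, CC(C)(C)[Si](C)(C)Cl
Why: Silylation of the secondary alcohol; the chloride/imidazole protocol is chosen because a silyl triflate could cleave the tert-butyl ester.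

Step 6
Reactants: 7 O13-TBS ether of 6
Product: 8 C17/C18 epoxide of 7 (both C17 epimers)
Conditions: mCPBA, NaHCO3, CH2Cl2, 0 °C to rt
Reagents that add atoms: mCPBA, OOC(=O)c1cccc(Cl)c1
Why: Prilezhaev epoxidation of the terminal alkene; silyl ether, acetonide and ester are inert to buffered peracid.

Step 7
Reactants: 8 C17/C18 epoxide of 7 (both C17 epimers)
Product: 9 C5–C18 epoxy ester with single C17/C18 oxirane (ring carbon R)
Conditions: (R,R)-(salen)Co(OAc) (1 mol%), H2O (0.55 equiv), THF, 0 °C to rt
Reagents that add atoms: none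
Why: Hydrolytic kinetic resolution under catalyst control; the R oxirane that remains has the C17 configuration of the target.

Step 8
Reactants: 9 C5–C18 epoxy ester with single C17/C18 oxirane (ring carbon R)
Product: 10 C5–C22 alcohol (17-OH; 13-OTBS; 7,9-acetonide; tert-butyl ester; C21=C22)
Conditions: CH2=CHCH2CH2MgBr, CuI (10 mol%), THF, -40 to -20 °C
Reagents that add atoms: but-3-en-1-ylmagnesium bromide, C=CCC[Mg]Br
Why: Copper-catalysed epoxide opening at C18; C17 keeps its C–O bond and configuration.

Step 9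
Reactants: 10 C5–C22 alcohol (17-OH; 13-OTBS; 7,9-acetonide; tert-butyl ester; C21=C22)
Product: 11 O17-TBS ether of 10
Conditions: TBSCl, imidazole, DMF, rt
Reagents that add atoms: tert-butyldimethylsilyl chloride, CC(C)(C)[Si](C)(C)Cl
Why: Standard silylation of a secondary alcohol.

Step 10
Reactants: 11 O17-TBS ether of 10
Product: 12 C21/C22 epoxide of 11 (both C21 epimers)
Conditions: mCPBA, NaHCO3, CH2Cl2, 0 °C to rt
Reagents that add atoms: mCPBA, OOC(=O)c1cccc(Cl)c1
Why: Prilezhaev epoxidation of the terminal alkene.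

Step 11
Reactants: 12 C21/C22 epoxide of 11 (both C21 epimers)
Product: 13 C5–C22 epoxy ester with single C21/C22 oxirane (ring carbon R)
Conditions: (R,R)-(salen)Co(OAc) (1 mol%), H2O (0.55 equiv), THF, 0 °C to rt
Reagents that add atoms: none
Why: Hydrolytic kinetic resolution; the R oxirane left behind corresponds to C21 of the target.

Step 12
Reactants: 13 C5–C22 epoxy ester with single C21/C22 oxirane (ring carbon R)
Product: 14 C5–C26 alcohol (21-OH; 13,17-bis-OTBS; 7,9-acetonide; tert-butyl ester; C25=C26)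
Conditions: CH2=CHCH2CH2MgBr, CuI (10 mol%), THF, -40 to -20 °C
Reagents that add atoms: but-3-en-1-ylmagnesium bromide, C=CCC[Mg]Br
Why: Copper-catalysed epoxide opening at C22; C21 retained.

Step 13
Reactants: 14 C5–C26 alcohol (21-OH; 13,17-bis-OTBS; 7,9-acetonide; tert-butyl ester; C25=C26)
Product: 15 O21-TBS ether of 14
Conditions: TBSCl, imidazole, DMF, rt
Reagents that add atoms: tert-butyldimethylsilyl chloride, CC(C)(C)[Si](C)(C)Cl
Why: Standard silylation of a secondary alcohol.

Step 14
Reactants: 15 O21-TBS ether of 14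
Product: 16 C25/C26 epoxide of 15 (both C25 epimers)
Conditions: mCPBA, NaHCO3, CH2Cl2, 0 °C to rt
Reagents that add atoms: mCPBA, OOC(=O)c1cccc(Cl)c1
Why: Prilezhaev epoxidation of the terminal alkene.

Step 15
Reactants: 16 C25/C26 epoxide of 15 (both C25 epimers)
Product: 17 C5–C26 epoxy ester with single C25/C26 oxirane (ring carbon S)
Conditions: (S,S)-(salen)Co(OAc) (1 mol%), H2O (0.55 equiv), THF, 0 °C to rt
Reagents that add atoms: none
Why: Hydrolytic kinetic resolution with the enantiomeric catalyst, because C25 has the opposite sense to C13, C17 and C21; the S oxirane should remain.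

Step 16
Reactants: 17 C5–C26 epoxy ester with single C25/C26 oxirane (ring carbon S)
Product: 18 C5 aldehyde of 17
Conditions: i-Bu2AlH (1.2 equiv), CH2Cl2, -78 °C; aq. KNaC4H4O6
Reagents that add atoms: none
Why: Partial reduction of the ester; the aluminium hemiacetal of a tert-butyl ester is stable at -78 °C and gives the aldehyde on work-up. Epoxide, acetonide and silyl ethers should be inert at this temperature.

Step 17
Reactants: 18 C5 aldehyde of 17
Product: 19 southern epoxide C4–C26 (C25/C26 oxirane; 13,17,21-tris-OTBS; 7,9-acetonide; C4=C5)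
Conditions: Ph3PCH3Br, KN(SiMe3)2, THF, -78 to 0 °C
Reagents that add atoms: methyltriphenylphosphonium bromide, [Br-].C[P+](c1ccccc1)(c1ccccc1)c1ccccc1
Why: Wittig methylenation adds C4; the non-stabilised ylide reacts at low temperature before β-elimination of the C7 acetal oxygen can occur and does not touch the epoxide.

Step 18
Reactants: 20 (E)-hept-2-en-1-ol
Product: 21 [(2R,3R)-3-butyloxiran-2-yl]methanol
Conditions: Ti(OiPr)4 (5 mol%), D-(-)-diisopropyl tartrate (6 mol%), t-BuOOH, 4 Å MS, CH2Cl2, -20 °C
Reagents that add atoms: tert-butyl hydroperoxide, CC(C)(C)OO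
Why: Sharpless asymmetric epoxidation; the D-tartrate ligand directs oxygen to the face that gives the (2R,3R) epoxy alcohol, fixing C35 and preparing C36.

Step 19
Reactants: 21 [(2R,3R)-3-butyloxiran-2-yl]methanol
Product: 22 (2S,3S)-3-methylheptane-1,2-diol
Conditions: Me3Al, hexane/CH2Cl2, 0 °C to rt
Reagents that add atoms: trimethylaluminium, C[Al](C)C
Why: Organoaluminium opening of a 2,3-epoxy alcohol: the aluminium alkoxide directs methyl to C3 with inversion (SN2). This sets C36 and gives the anti relation between O35 and the C36 methyl.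

Step 20
Reactants: 22 (2S,3S)-3-methylheptane-1,2-diol
Product: 23 (2S)-2-[(2S)-hexan-2-yl]oxirane
Conditions: NaH, 1-(p-toluenesulfonyl)imidazole, THF, 0 °C to rt
Reagents that add atoms: none
Why: One-pot epoxide formation: the primary alkoxide is sulfonylated selectively and displaced by the C35 alkoxide (3-exo-tet), so C35 keeps its C–O bond and configuration.

Step 21
Reactants: 23 (2S)-2-[(2S)-hexan-2-yl]oxirane
Product: 24 (4R,5S)-5-methylnon-1-en-4-ol
Conditions: CH2=CHMgBr, CuI (10 mol%), THF, -40 to -20 °C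
Reagents that add atoms: vinylmagnesium bromide, C=C[Mg]Br
Why: Copper-catalysed opening at the unsubstituted C34 gives the homoallylic alcohol; C35 and C36 are untouched.

Step 22
Reactants: 24 (4R,5S)-5-methylnon-1-en-4-ol
Product: 25 O-PMB ether of 24
Conditions: NaH, PMBCl, Bu4NI (cat.), THF/DMF, 0 °C to rt
Reagents that add atoms: 4-methoxybenzyl chloride, COc1ccc(CCl)cc1
Why: Williamson etherification; PMB is placed on O35 before O33 exists, so that O35 alone can later be freed oxidatively.

Step 23
Reactants: 25 O-PMB ether of 24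
Product: 26 C32/C33 epoxide of 25 (both C33 epimers)
Conditions: mCPBA, NaHCO3, CH2Cl2, 0 °C
Reagents that add atoms: mCPBA, OOC(=O)c1cccc(Cl)c1
Why: Prilezhaev epoxidation; the PMB ether tolerates buffered peracid and little substrate control is expected, hence the resolution that follows.

Step 24
Reactants: 26 C32/C33 epoxide of 25 (both C33 epimers)
Product: 27 (2S)-2-{(2R,3S)-2-[(4-methoxyphenyl)methoxy]-3-methylheptyl}oxirane
Conditions: (S,S)-(salen)Co(OAc) (1 mol%), H2O (0.55 equiv), THF, 0 °C to rt
Reagents that add atoms: none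
Why: Hydrolytic kinetic resolution; the S oxirane that should remain has the C33 configuration of the target, syn to O35.

Step 25
Reactants: 27 (2S)-2-{(2R,3S)-2-[(4-methoxyphenyl)methoxy]-3-methylheptyl}oxirane
Product: 28 (6R,8R,9S)-8-[(4-methoxyphenyl)methoxy]-9-methyltridec-1-en-6-ol
Conditions: CH2=CHCH2CH2MgBr, CuI (10 mol%), THF, -40 to -20 °C
Reagents that add atoms: but-3-en-1-ylmagnesium bromide, C=CCC[Mg]Br
Why: Copper-catalysed epoxide opening at C32 brings in C28–C31 with the alkene for the last epoxide; C33 is retained.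

Step 26
Reactants: 28 (6R,8R,9S)-8-[(4-methoxyphenyl)methoxy]-9-methyltridec-1-en-6-ol
Product: 29 O33-TBS ether of 28
Conditions: TBSCl, imidazole, DMF, rt
Reagents that add atoms: tert-butyldimethylsilyl chloride, CC(C)(C)[Si](C)(C)Cl
Why: Standard silylation; O33 and O35 now carry different groups.

Step 27
Reactants: 29 O33-TBS ether of 28
Product: 30 C28/C29 epoxide of 29 (both C29 epimers)
Conditions: mCPBA, NaHCO3, CH2Cl2, 0 °C
Reagents that add atoms: mCPBA, OOC(=O)c1cccc(Cl)c1
Why: Prilezhaev epoxidation of the terminal alkene.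

Step 28
Reactants: 30 C28/C29 epoxide of 29 (both C29 epimers)
Product: 31 northern epoxide C28–C40 (C28/C29 oxirane with ring carbon S; 33-OTBS; 35-OPMB)
Conditions: (S,S)-(salen)Co(OAc) (1 mol%), H2O (0.55 equiv), THF, 0 °C to rt
Reagents that add atoms: none
Why: Hydrolytic kinetic resolution; the S oxirane left behind carries the C29 configuration of the target.

Step 29
Reactants: 32 1,3-dithiane
Product: 34 2-(tert-butyldimethylsilyl)-1,3-dithiane, via 2-lithio-1,3-dithiane 33 (not isolated)
Conditions: n-BuLi, THF, -30 °C; TBSCl, -78 °C to rt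
Reagents that add atoms: tert-butyldimethylsilyl chloride, CC(C)(C)[Si](C)(C)Cl
Why: Corey–Seebach deprotonation of the dithiane at C2 and C-silylation of the anion.

Step 30
Reactants: 34 2-(tert-butyldimethylsilyl)-1,3-dithiane; 19 southern epoxide C4–C26; 31 northern epoxide C28–C40
Product: 38 C4–C40 dithiane alcohol (C27 dithiane; O25-TBS; O29-H), via silyl lithiodithiane 35 (not isolated), via C25 lithium alkoxide 36 (not isolated), via Brook-shifted C27 anion 37 (not isolated)
Conditions: t-BuLi, Et2O, -78 to -45 °C; 19, Et2O, -78 to -25 °C; then 31, THF/HMPA, -78 to 0 °C; aq. NH4Cl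
Reagents that add atoms: none
Why: t-BuLi removes the C2 proton of 34 to give 35, which in ether opens 19 by SN2 at the unsubstituted C26 to give alkoxide 36; in ether the lithium alkoxide is tightly paired and silicon stays on carbon. Adding THF/HMPA loosens the ion pair, so the alkoxide attacks silicon and the 1,4-Brook shift moves TBS from C27 to O25, releasing the sulfur-stabilised anion 37, which opens 31 at C28; protonation gives 38. The closest known reaction type is the three-component linchpin coupling of a 2-silyl-1,3-dithiane with two different epoxides under solvent-controlled Brook rearrangement (anion relay). No ring is closed and no stereocentre is created: C25 and C29 keep their C–O bonds because attack occurs only at the CH2 termini. The step needs each epoxide to react once and in the right order; the solvent gate should ensure this, since 37 cannot form before the polar cosolvent is added and 19 should be consumed by then. Regioselectivity rests on the steric difference between the CH2 and CH termini of monosubstituted epoxides. The alkene, acetonide, silyl ethers and PMB ether carry no acidic or electrophilic site for the dithiane anions. The silyl transfer leaves O25 protected and O29 free, which is the pattern the C27 reduction needs.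

Step 31
Reactants: 38 C4–C40 dithiane alcohol (C27 dithiane; O25-TBS; O29-H)
Product: 39 C27 ketone (29-OH; 25-OTBS)
Conditions: MeI, CaCO3, MeCN/H2O (9:1), 40 °C
Reagents that add atoms: water, O
Why: Alkylative dithiane hydrolysis: S-methylation turns sulfur into a leaving group, water adds and CaCO3 takes up HI. The near-neutral medium spares alkene, PMB, silyl ethers and acetonide and limits retro-aldol or elimination of the β-hydroxy ketone.

Step 32
Reactants: 39 C27 ketone (29-OH; 25-OTBS)
Product: 40 27,29-anti diol (27-OH; 29-OH; 25-OTBS)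
Conditions: Me4NBH(OAc)3, MeCN/AcOH (1:1), -30 to -20 °C
Reagents that add atoms: none
Why: Evans–Saksena reduction: O29-H exchanges onto boron and hydride is delivered intramolecularly through a chair transition state with the C29 substituent equatorial, giving 27,29-anti. The silylated O25 cannot direct, so the 25,27-syn relation follows.

Step 33
Reactants: 40 27,29-anti diol (27-OH; 29-OH; 25-OTBS)
Product: 41 27,29-acetonide (terminal alkene; 35-OPMB)
Conditions: Me2C(OMe)2, PPTS, CH2Cl2, rt
Reagents that add atoms: 2,2-dimethoxypropane, COC(C)(C)OC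
Why: Acetal exchange protects both hydroxyls in one step; the 13C shifts of the acetal carbons should confirm the anti relation.

Step 34
Reactants: 42 ethyl but-2-ynoate
Product: 43 ethyl (Z)-3-iodobut-2-enoate
Conditions: NaI, AcOH, 115 °C
Reagents that add atoms: sodium iodide, [Na+].[I-]
Why: Conjugate addition of iodide to the ynoate followed by protonation is a net anti hydroiodination and should give the Z iodoenoate.

Step 35
Reactants: 41 27,29-acetonide (terminal alkene; 35-OPMB); 43 ethyl (Z)-3-iodobut-2-enoate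
Product: 45 C1–C40 ethyl (2Z)-enoate (35-OPMB), via C4 alkyl-9-BBN borane 44 (not isolated)
Conditions: 9-BBN, THF, 0 °C to rt; then 43, Pd(dppf)Cl2 (10 mol%), AsPh3, Cs2CO3, DMF/H2O, rt
Reagents that add atoms: none
Why: Anti-Markovnikov hydroboration of the only alkene puts boron on C4, and the B-alkyl Suzuki–Miyaura coupling forms C3–C4 with retention of the vinyl iodide geometry, giving the 2Z enoate.

Step 36
Reactants: 45 C1–C40 ethyl (2Z)-enoate (35-OPMB)
Product: 46 C35 alcohol (ethyl ester)
Conditions: DDQ, CH2Cl2/pH 7 buffer, 0 °C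
Reagents that add atoms: none
Why: Oxidative PMB cleavage (benzylic hydride abstraction, hydrolysis of the oxocarbenium ion); the buffer protects the acetonides, and the electron-poor enoate and silyl ethers are inert.

Step 37
Reactants: 46 C35 alcohol (ethyl ester)
Product: 47 seco acid (35-OH; C1 acid)
Conditions: LiOH, THF/MeOH/H2O, 40 °C; then aq. HCl to pH 4
Reagents that add atoms: lithium hydroxide, [Li+].[OH-]
Why: Saponification of the ethyl ester; hydroxide at moderate temperature should hydrolyse without the γ-deprotonation that could scramble the Z geometry.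

Step 38
Reactants: 47 seco acid (35-OH; C1 acid)
Product: 49 protected 36-membered macrolactone, via mixed anhydride 48 (not isolated)
Conditions: 2,4,6-Cl3C6H2COCl, Et3N, THF, rt; then slow addition to DMAP, toluene, 80 °C (final 1 mM)
Reagents that add atoms: none
Why: Yamaguchi macrolactonisation: the mixed anhydride is attacked by DMAP at the less hindered carbonyl and the acylpyridinium acylates O35 intramolecularly at high dilution. O35 is the only free hydroxyl, which fixes the ring size at 36.

Step 39
Reactants: 49 protected 36-membered macrolactone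
Product: 50 CNP0126363.4
Conditions: aq. HF (48%), MeCN, 0 °C to rt
Reagents that add atoms: none
Why: Global acidic deprotection: fluoride-assisted Si–O cleavage of the five silyl ethers and hydrolysis of both acetonides in one operation; the low temperature limits acyl migration of the lactone.

## Compound list

1 | tert-butyl 2-[(4R,6S)-6-(hydroxymethyl)-2,2-dimethyl-1,3-dioxan-4-yl]acetate (C5–C10 unit) | OC[C@@H](O1)C[C@@H](OC1(C)C)CC(=O)OC(C)(C)C | starting material
2 | C10 triflate of 1 | FC(F)(F)S(=O)(=O)OC[C@@H](O1)C[C@@H](OC1(C)C)CC(=O)OC(C)(C)C | intermediate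
3 | tert-butyl 2-[(4R,6R)-2,2-dimethyl-6-(pent-4-en-1-yl)-1,3-dioxan-4-yl]acetate (C5–C14) | C=CCCC[C@@H](O1)C[C@@H](OC1(C)C)CC(=O)OC(C)(C)C | intermediate
4 | C13/C14 epoxide of 3, both C13 epimers | C1OC1CCC[C@@H](O2)C[C@@H](OC2(C)C)CC(=O)OC(C)(C)C | intermediate
5 | tert-butyl 2-[(4R,6R)-2,2-dimethyl-6-{3-[(2R)-oxiran-2-yl]propyl}-1,3-dioxan-4-yl]acetate | C1[C@H](O1)CCC[C@@H](O2)C[C@@H](OC2(C)C)CC(=O)OC(C)(C)C | intermediate
6 | tert-butyl 2-[(4R,6R)-6-[(4S)-4-hydroxynon-8-en-1-yl]-2,2-dimethyl-1,3-dioxan-4-yl]acetate (C5–C18, 13-OH) | C=CCCC[C@H](O)CCC[C@@H](O1)C[C@@H](OC1(C)C)CC(=O)OC(C)(C)C | intermediate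
7 | O13-TBS ether of 6 | C=CCCC[C@H](O[Si](C)(C)C(C)(C)C)CCC[C@@H](O1)C[C@@H](OC1(C)C)CC(=O)OC(C)(C)C | intermediate
8 | C17/C18 epoxide of 7, both C17 epimers | C1OC1CCC[C@H](O[Si](C)(C)C(C)(C)C)CCC[C@@H](O2)C[C@@H](OC2(C)C)CC(=O)OC(C)(C)C | intermediate
9 | C5–C18 epoxy ester, single C17/C18 oxirane (ring carbon R), 13-OTBS, 7,9-acetonide | C1[C@H](O1)CCC[C@H](O[Si](C)(C)C(C)(C)C)CCC[C@@H](O2)C[C@@H](OC2(C)C)CC(=O)OC(C)(C)C | intermediate
10 | C5–C22 alcohol: 17-OH, 13-OTBS, 7,9-acetonide, tert-butyl ester, C21=C22; centres arranged as in the target | C=CCCC[C@H](O)CCC[C@H](O[Si](C)(C)C(C)(C)C)CCC[C@@H](O1)C[C@@H](OC1(C)C)CC(=O)OC(C)(C)C | intermediate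
11 | O17-TBS ether of 10 | C=CCCC[C@H](O[Si](C)(C)C(C)(C)C)CCC[C@H](O[Si](C)(C)C(C)(C)C)CCC[C@@H](O1)C[C@@H](OC1(C)C)CC(=O)OC(C)(C)C | intermediate
12 | C21/C22 epoxide of 11, both C21 epimers | C1OC1CCC[C@H](O[Si](C)(C)C(C)(C)C)CCC[C@H](O[Si](C)(C)C(C)(C)C)CCC[C@@H](O2)C[C@@H](OC2(C)C)CC(=O)OC(C)(C)C | intermediate
13 | C5–C22 epoxy ester, single C21/C22 oxirane (ring carbon R), 13,17-bis-OTBS, 7,9-acetonide | C1[C@H](O1)CCC[C@H](O[Si](C)(C)C(C)(C)C)CCC[C@H](O[Si](C)(C)C(C)(C)C)CCC[C@@H](O2)C[C@@H](OC2(C)C)CC(=O)OC(C)(C)C | intermediate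
14 | C5–C26 alcohol: 21-OH, 13,17-bis-OTBS, 7,9-acetonide, tert-butyl ester, C25=C26; centres arranged as in the target | C=CCCC[C@H](O)CCC[C@H](O[Si](C)(C)C(C)(C)C)CCC[C@H](O[Si](C)(C)C(C)(C)C)CCC[C@@H](O1)C[C@@H](OC1(C)C)CC(=O)OC(C)(C)C | intermediate
15 | O21-TBS ether of 14 | C=CCCC[C@H](O[Si](C)(C)C(C)(C)C)CCC[C@H](O[Si](C)(C)C(C)(C)C)CCC[C@H](O[Si](C)(C)C(C)(C)C)CCC[C@@H](O1)C[C@@H](OC1(C)C)CC(=O)OC(C)(C)C | intermediate
16 | C25/C26 epoxide of 15, both C25 epimers | C1OC1CCC[C@H](O[Si](C)(C)C(C)(C)C)CCC[C@H](O[Si](C)(C)C(C)(C)C)CCC[C@H](O[Si](C)(C)C(C)(C)C)CCC[C@@H](O2)C[C@@H](OC2(C)C)CC(=O)OC(C)(C)C | intermediate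
17 | C5–C26 epoxy ester, single C25/C26 oxirane (ring carbon S), 13,17,21-tris-OTBS, 7,9-acetonide | C1[C@@H](O1)CCC[C@H](O[Si](C)(C)C(C)(C)C)CCC[C@H](O[Si](C)(C)C(C)(C)C)CCC[C@H](O[Si](C)(C)C(C)(C)C)CCC[C@@H](O2)C[C@@H](OC2(C)C)CC(=O)OC(C)(C)C | intermediate
18 | C5 aldehyde of 17 | C1[C@@H](O1)CCC[C@H](O[Si](C)(C)C(C)(C)C)CCC[C@H](O[Si](C)(C)C(C)(C)C)CCC[C@H](O[Si](C)(C)C(C)(C)C)CCC[C@@H](O2)C[C@@H](OC2(C)C)CC=O | intermediate
19 | southern epoxide C4–C26: (S)-C25/C26 oxirane, 13,17,21-tris-OTBS, 7,9-syn-acetonide, C4=C5 | C1[C@@H](O1)CCC[C@H](O[Si](C)(C)C(C)(C)C)CCC[C@H](O[Si](C)(C)C(C)(C)C)CCC[C@H](O[Si](C)(C)C(C)(C)C)CCC[C@@H](O2)C[C@@H](OC2(C)C)CC=C | intermediate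
20 | (E)-hept-2-en-1-ol | CCCC/C=C/CO | starting material
21 | [(2R,3R)-3-butyloxiran-2-yl]methanol | CCCC[C@H]1O[C@@H]1CO | intermediate
22 | (2S,3S)-3-methylheptane-1,2-diol | CCCC[C@H](C)[C@H](O)CO | intermediate
23 | (2S)-2-[(2S)-hexan-2-yl]oxirane (C34–C40) | CCCC[C@H](C)[C@H](O1)C1 | intermediate
24 | (4R,5S)-5-methylnon-1-en-4-ol (C32–C40) | CCCC[C@H](C)[C@H](O)CC=C | intermediate
25 | O-PMB ether of 24 | CCCC[C@H](C)[C@H](OCc1ccc(OC)cc1)CC=C | intermediate
26 | C32/C33 epoxide of 25, both C33 epimers | CCCC[C@H](C)[C@H](OCc1ccc(OC)cc1)CC1CO1 | intermediate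
27 | (2S)-2-{(2R,3S)-2-[(4-methoxyphenyl)methoxy]-3-methylheptyl}oxirane | CCCC[C@H](C)[C@H](OCc1ccc(OC)cc1)C[C@H](O1)C1 | intermediate
28 | (6R,8R,9S)-8-[(4-methoxyphenyl)methoxy]-9-methyltridec-1-en-6-ol (C28–C40, 33-OH) | CCCC[C@H](C)[C@H](OCc1ccc(OC)cc1)C[C@H](O)CCCC=C | intermediate
29 | O33-TBS ether of 28 | CCCC[C@H](C)[C@H](OCc1ccc(OC)cc1)C[C@H](O[Si](C)(C)C(C)(C)C)CCCC=C | intermediate
30 | C28/C29 epoxide of 29, both C29 epimers | CCCC[C@H](C)[C@H](OCc1ccc(OC)cc1)C[C@H](O[Si](C)(C)C(C)(C)C)CCCC1CO1 | intermediate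
31 | northern epoxide C28–C40: (S)-C28/C29 oxirane, 33-OTBS, 35-OPMB | CCCC[C@H](C)[C@H](OCc1ccc(OC)cc1)C[C@H](O[Si](C)(C)C(C)(C)C)CCC[C@H](O1)C1 | intermediate
32 | 1,3-dithiane | C1CSCSC1 | starting material
33 | 2-lithio-1,3-dithiane | [Li]C1SCCCS1 | intermediate
34 | 2-(tert-butyldimethylsilyl)-1,3-dithiane | CC(C)(C)[Si](C)(C)C1SCCCS1 | intermediate
35 | 2-lithio-2-(tert-butyldimethylsilyl)-1,3-dithiane | [Li]C1([Si](C)(C)C(C)(C)C)SCCCS1 | intermediate
36 | lithium C25-alkoxide of the C4–C27 adduct, TBS still on C27 | CC(C)(C)[Si](C)(C)C1(SCCCS1)C[C@@H](O[Li])CCC[C@H](O[Si](C)(C)C(C)(C)C)CCC[C@H](O[Si](C)(C)C(C)(C)C)CCC[C@H](O[Si](C)(C)C(C)(C)C)CCC[C@@H](O2)C[C@@H](OC2(C)C)CC=C | intermediate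
37 | C27-lithio dithiane of the C4–C27 chain, TBS on O25 | [Li]C1(SCCCS1)C[C@@H](O[Si](C)(C)C(C)(C)C)CCC[C@H](O[Si](C)(C)C(C)(C)C)CCC[C@H](O[Si](C)(C)C(C)(C)C)CCC[C@H](O[Si](C)(C)C(C)(C)C)CCC[C@@H](O2)C[C@@H](OC2(C)C)CC=C | intermediate
38 | C4–C40 chain with C27 dithiane, O25-TBS, O29-H | CCCC[C@H](C)[C@H](OCc1ccc(OC)cc1)C[C@H](O[Si](C)(C)C(C)(C)C)CCC[C@H](O)CC2(SCCCS2)C[C@@H](O[Si](C)(C)C(C)(C)C)CCC[C@H](O[Si](C)(C)C(C)(C)C)CCC[C@H](O[Si](C)(C)C(C)(C)C)CCC[C@H](O[Si](C)(C)C(C)(C)C)CCC[C@@H](O3)C[C@@H](OC3(C)C)CC=C | intermediate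
39 | C27 ketone, 29-OH, 25-OTBS | CCCC[C@H](C)[C@H](OCc1ccc(OC)cc1)C[C@H](O[Si](C)(C)C(C)(C)C)CCC[C@H](O)CC(=O)C[C@@H](O[Si](C)(C)C(C)(C)C)CCC[C@H](O[Si](C)(C)C(C)(C)C)CCC[C@H](O[Si](C)(C)C(C)(C)C)CCC[C@H](O[Si](C)(C)C(C)(C)C)CCC[C@@H](O3)C[C@@H](OC3(C)C)CC=C | intermediate
40 | 27,29-anti diol, 25-OTBS | CCCC[C@H](C)[C@H](OCc1ccc(OC)cc1)C[C@H](O[Si](C)(C)C(C)(C)C)CCC[C@H](O)C[C@@H](O)C[C@@H](O[Si](C)(C)C(C)(C)C)CCC[C@H](O[Si](C)(C)C(C)(C)C)CCC[C@H](O[Si](C)(C)C(C)(C)C)CCC[C@H](O[Si](C)(C)C(C)(C)C)CCC[C@@H](O3)C[C@@H](OC3(C)C)CC=C | intermediate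
41 | 27,29-acetonide of 40 | CCCC[C@H](C)[C@H](OCc1ccc(OC)cc1)C[C@H](O[Si](C)(C)C(C)(C)C)CCC[C@H](O2)C[C@@H](OC2(C)C)C[C@@H](O[Si](C)(C)C(C)(C)C)CCC[C@H](O[Si](C)(C)C(C)(C)C)CCC[C@H](O[Si](C)(C)C(C)(C)C)CCC[C@H](O[Si](C)(C)C(C)(C)C)CCC[C@@H](O3)C[C@@H](OC3(C)C)CC=C | intermediate
42 | ethyl but-2-ynoate | CC#CC(=O)OCC | starting material
43 | ethyl (Z)-3-iodobut-2-enoate | I/C(C)=C\C(=O)OCC | intermediate
44 | C4 B-alkyl-9-borabicyclo[3.3.1]nonane from 41 | CCCC[C@H](C)[C@H](OCc1ccc(OC)cc1)C[C@H](O[Si](C)(C)C(C)(C)C)CCC[C@H](O2)C[C@@H](OC2(C)C)C[C@@H](O[Si](C)(C)C(C)(C)C)CCC[C@H](O[Si](C)(C)C(C)(C)C)CCC[C@H](O[Si](C)(C)C(C)(C)C)CCC[C@H](O[Si](C)(C)C(C)(C)C)CCC[C@@H](O3)C[C@@H](OC3(C)C)CCCB4C5CCCC4CCC5 | intermediate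
45 | C1–C40 ethyl (2Z)-enoate, 35-OPMB | CCCC[C@H](C)[C@H](OCc1ccc(OC)cc1)C[C@H](O[Si](C)(C)C(C)(C)C)CCC[C@H](O2)C[C@@H](OC2(C)C)C[C@@H](O[Si](C)(C)C(C)(C)C)CCC[C@H](O[Si](C)(C)C(C)(C)C)CCC[C@H](O[Si](C)(C)C(C)(C)C)CCC[C@H](O[Si](C)(C)C(C)(C)C)CCC[C@@H](O3)C[C@@H](OC3(C)C)CCC/C(C)=C\C(=O)OCC | intermediate
46 | C35 alcohol, ethyl (2Z)-enoate | CCCC[C@H](C)[C@H](O)C[C@H](O[Si](C)(C)C(C)(C)C)CCC[C@H](O2)C[C@@H](OC2(C)C)C[C@@H](O[Si](C)(C)C(C)(C)C)CCC[C@H](O[Si](C)(C)C(C)(C)C)CCC[C@H](O[Si](C)(C)C(C)(C)C)CCC[C@H](O[Si](C)(C)C(C)(C)C)CCC[C@@H](O3)C[C@@H](OC3(C)C)CCC/C(C)=C\C(=O)OCC | intermediate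
47 | seco acid: 35-OH, C1 acid | CCCC[C@H](C)[C@H](O)C[C@H](O[Si](C)(C)C(C)(C)C)CCC[C@H](O2)C[C@@H](OC2(C)C)C[C@@H](O[Si](C)(C)C(C)(C)C)CCC[C@H](O[Si](C)(C)C(C)(C)C)CCC[C@H](O[Si](C)(C)C(C)(C)C)CCC[C@H](O[Si](C)(C)C(C)(C)C)CCC[C@@H](O3)C[C@@H](OC3(C)C)CCC/C(C)=C\C(=O)O | intermediate
48 | mixed anhydride of 47 with 2,4,6-trichlorobenzoic acid | CCCC[C@H](C)[C@H](O)C[C@H](O[Si](C)(C)C(C)(C)C)CCC[C@H](O2)C[C@@H](OC2(C)C)C[C@@H](O[Si](C)(C)C(C)(C)C)CCC[C@H](O[Si](C)(C)C(C)(C)C)CCC[C@H](O[Si](C)(C)C(C)(C)C)CCC[C@H](O[Si](C)(C)C(C)(C)C)CCC[C@@H](O3)C[C@@H](OC3(C)C)CCC/C(C)=C\C(=O)OC(=O)c4c(Cl)cc(Cl)cc4Cl | intermediate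
49 | protected 36-membered macrolactone: 13,17,21,25,33-penta-OTBS, 7,9- and 27,29-acetonides | CCCC[C@H](C)[C@H]1C[C@H](O[Si](C)(C)C(C)(C)C)CCC[C@H](O2)C[C@@H](OC2(C)C)C[C@@H](O[Si](C)(C)C(C)(C)C)CCC[C@H](O[Si](C)(C)C(C)(C)C)CCC[C@H](O[Si](C)(C)C(C)(C)C)CCC[C@H](O[Si](C)(C)C(C)(C)C)CCC[C@@H](O3)C[C@@H](OC3(C)C)CCC/C(C)=C\C(=O)O1 | intermediate
50 | CNP0126363.4 | CCCC[C@H](C)[C@H]1C[C@H](O)CCC[C@H](O)C[C@@H](O)C[C@@H](O)CCC[C@H](O)CCC[C@H](O)CCC[C@H](O)CCC[C@@H](O)C[C@@H](O)CCC/C(C)=C\C(=O)O1 | target

## Step count and least certain steps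

Total: 39 steps. Longest linear sequence: 26 steps (steps 1–17, 30–33 and 35–39). The northern epoxide takes 11 steps (18–28), the linchpin one (29) and the iodoenoate one (34).

Step 30 (key step). The most likely failure is loss of the solvent gate: if silicon migrates before 19 is consumed, 37 forms early and adds a second molecule of 19. If the migration is incomplete after the cosolvent is added, 31 is not opened. Proton transfer to the dithiane anions from adventitious acid would also stop the relay. Fallback: the two bonds are made in separate operations. Setting out from 19 and 32, the anion 33 opens 19 at C26 to give the C4–C27 dithiane alcohol F1. Silylation (TBSCl, imidazole) gives its O25-TBS ether F2. Deprotonation of F2 (t-BuLi, THF/HMPA) and addition of 31 returns to 38.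

Step 1. What may go wrong is attack or enolisation at the tert-butyl ester by the Grignard reagent, followed by β-elimination of the acetal oxygen. Displacement at the β-oxygenated carbon could also be sluggish, so that the triflate decomposes. Fallback: a softer carbon nucleophile and a reductive step. Setting out from 1 (through 2), the lithio derivative of but-3-enyl phenyl sulfone (n-BuLi, THF, -78 °C) is alkylated by the triflate to give the C11 sulfone F3. Reductive desulfonylation (sodium amalgam, Na2HPO4, MeOH, -20 °C) returns to 3.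

Step 16. What may go wrong is over-reduction to the primary alcohol, or hydride opening of the terminal epoxide if the temperature rises. Fallback: the oxidation level is adjusted before the epoxide exists. Setting out from 15, LiAlH4 (THF, 0 °C) gives the C5 primary alcohol F4. mCPBA gives the epoxide mixture F5, and resolution with (S,S)-(salen)Co(OAc) and water gives the single epoxy alcohol F6. Dess–Martin oxidation (NaHCO3, CH2Cl2) returns to 18.

Step 32. What may go wrong is erosion of the anti selectivity through intermolecular hydride delivery. The silyloxy group on the other side of the ketone may also disturb the chair transition state. Fallback: intramolecular hydride transfer of the Evans–Tishchenko type. Setting out from 39, benzaldehyde and SmI2 (cat., THF, -10 °C) give the 27,29-anti diol mono-ester F7 (benzoate on O29, free 27-OH). Reductive removal of the benzoate (i-Bu2AlH, CH2Cl2, -78 °C) returns to 40.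

Step 38. What may go wrong is isomerisation of the Z-enoate during activation (reversible conjugate addition of DMAP or ketene formation). Intermolecular acylation may also outrun ring closure, because O35 is hindered by C36. Fallback: the ester is formed intermolecularly and the ring is closed by carbon–carbon coupling. Setting out from 41, DDQ gives the C35 alcohol F8. This is acylated with (Z)-3-iodobut-2-enoic acid F9 (from 43 with LiOH), activated as the acid chloride with 1-chloro-N,N,2-trimethylpropenylamine and pyridine, to give the iodoenoate ester F10. Hydroboration of its terminal alkene with 9-BBN and intramolecular B-alkyl Suzuki–Miyaura coupling (Pd(dppf)Cl2, AsPh3, Cs2CO3, high dilution) returns to 49.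

## Further compounds

F1 | step 30 | C4–C27 dithiane alcohol (1,3-dithian-2-yl at C27, 25-OH) | S1CCCSC1C[C@@H](O)CCC[C@H](O[Si](C)(C)C(C)(C)C)CCC[C@H](O[Si](C)(C)C(C)(C)C)CCC[C@H](O[Si](C)(C)C(C)(C)C)CCC[C@@H](O2)C[C@@H](OC2(C)C)CC=C
F2 | step 30 | O25-TBS ether of F1 | S1CCCSC1C[C@@H](O[Si](C)(C)C(C)(C)C)CCC[C@H](O[Si](C)(C)C(C)(C)C)CCC[C@H](O[Si](C)(C)C(C)(C)C)CCC[C@H](O[Si](C)(C)C(C)(C)C)CCC[C@@H](O2)C[C@@H](OC2(C)C)CC=C
F3 | step 1 | C11 phenylsulfonyl derivative of 3, both C11 epimers | C=CCC(S(=O)(=O)c1ccccc1)C[C@@H](O2)C[C@@H](OC2(C)C)CC(=O)OC(C)(C)C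
F4 | step 16 | C5 primary alcohol from 15 | C=CCCC[C@H](O[Si](C)(C)C(C)(C)C)CCC[C@H](O[Si](C)(C)C(C)(C)C)CCC[C@H](O[Si](C)(C)C(C)(C)C)CCC[C@@H](O1)C[C@@H](OC1(C)C)CCO
F5 | step 16 | C25/C26 epoxide of F4, both C25 epimers | C1OC1CCC[C@H](O[Si](C)(C)C(C)(C)C)CCC[C@H](O[Si](C)(C)C(C)(C)C)CCC[C@H](O[Si](C)(C)C(C)(C)C)CCC[C@@H](O2)C[C@@H](OC2(C)C)CCO
F6 | step 16 | epoxy alcohol with single C25/C26 oxirane (ring carbon S) | C1[C@@H](O1)CCC[C@H](O[Si](C)(C)C(C)(C)C)CCC[C@H](O[Si](C)(C)C(C)(C)C)CCC[C@H](O[Si](C)(C)C(C)(C)C)CCC[C@@H](O2)C[C@@H](OC2(C)C)CCO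
F7 | step 32 | O29 benzoate of the 27,29-anti diol (27-OH free) | CCCC[C@H](C)[C@H](OCc1ccc(OC)cc1)C[C@H](O[Si](C)(C)C(C)(C)C)CCC[C@H](OC(=O)c2ccccc2)C[C@@H](O)C[C@@H](O[Si](C)(C)C(C)(C)C)CCC[C@H](O[Si](C)(C)C(C)(C)C)CCC[C@H](O[Si](C)(C)C(C)(C)C)CCC[C@H](O[Si](C)(C)C(C)(C)C)CCC[C@@H](O3)C[C@@H](OC3(C)C)CC=C
F8 | step 38 | C35 alcohol from 41 | CCCC[C@H](C)[C@H](O)C[C@H](O[Si](C)(C)C(C)(C)C)CCC[C@H](O2)C[C@@H](OC2(C)C)C[C@@H](O[Si](C)(C)C(C)(C)C)CCC[C@H](O[Si](C)(C)C(C)(C)C)CCC[C@H](O[Si](C)(C)C(C)(C)C)CCC[C@H](O[Si](C)(C)C(C)(C)C)CCC[C@@H](O3)C[C@@H](OC3(C)C)CC=C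
F9 | step 38 | (Z)-3-iodobut-2-enoic acid | I/C(C)=C\C(=O)O
F10 | step 38 | O35 (Z)-3-iodobut-2-enoate of F8 | CCCC[C@H](C)[C@H](OC(=O)/C=C(C)\I)C[C@H](O[Si](C)(C)C(C)(C)C)CCC[C@H](O2)C[C@@H](OC2(C)C)C[C@@H](O[Si](C)(C)C(C)(C)C)CCC[C@H](O[Si](C)(C)C(C)(C)C)CCC[C@H](O[Si](C)(C)C(C)(C)C)CCC[C@H](O[Si](C)(C)C(C)(C)C)CCC[C@@H](O3)C[C@@H](OC3(C)C)CC=C
A1 | alternative 1 | protected 36-membered macrolactone with C11=C12 alkene | CCCC[C@H](C)[C@H]4C[C@H](O[Si](C)(C)C(C)(C)C)CCC[C@H](O[Si](C)(C)C(C)(C)C)C[C@@H](O2)C[C@@H](OC2(C)C)CCC[C@H](O[Si](C)(C)C(C)(C)C)CCC[C@H](O[Si](C)(C)C(C)(C)C)CCC[C@H](OCc3ccc(OC)cc3)/C=C/C[C@@H](O1)C[C@@H](OC1(C)C)CCC/C(C)=C\C(=O)O4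
A2 | alternative 1 | open-chain diene ester with vinyl groups at C11 and C12 | CCCC[C@H](C)[C@H](OC(=O)/C=C(C)\CCC[C@H]1C[C@@H](CC=C)OC(C)(C)O1)C[C@H](O[Si](C)(C)C(C)(C)C)CCC[C@H](O[Si](C)(C)C(C)(C)C)C[C@@H](O2)C[C@@H](OC2(C)C)CCC[C@H](O[Si](C)(C)C(C)(C)C)CCC[C@H](O[Si](C)(C)C(C)(C)C)CCC[C@H](OCc3ccc(OC)cc3)C=C
A3 | alternative 2 | (4R,8R)-undeca-1,10-diene-4,8-diol (C6–C16) | C=CC[C@H](O)CCC[C@@H](O)CC=C
A4 | alternative 2 | pentane-1,5-diol | OCCCCCO
A5 | alternative 2 | allyl acetate | CC(=O)OCC=C
A6 | alternative 3 | C4–C40 (E)-23-ene-21,25-anti-diol | CCCC[C@H](C)[C@H](OCc1ccc(OC)cc1)C[C@H](O[Si](C)(C)C(C)(C)C)CCC[C@H](O[Si](C)(C)C(C)(C)C)C[C@@H](O[Si](C)(C)C(C)(C)C)C[C@@H](O)/C=C/C[C@H](O)CCC[C@H](O[Si](C)(C)C(C)(C)C)CCC[C@H](O[Si](C)(C)C(C)(C)C)CCC[C@@H](O2)C[C@@H](OC2(C)C)CCCOC(=O)C(C)(C)C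
A7 | alternative 3 | C25–C40 aldehyde (C25 formyl; 27,29,33-tris-OTBS; 35-OPMB) | CCCC[C@H](C)[C@H](OCc1ccc(OC)cc1)C[C@H](O[Si](C)(C)C(C)(C)C)CCC[C@H](O[Si](C)(C)C(C)(C)C)C[C@@H](O[Si](C)(C)C(C)(C)C)CC=O
A8 | alternative 3 | C4–C21 aldehyde (C21 formyl; 13,17-bis-OTBS; 7,9-acetonide; C4 pivalate) | O=CCCC[C@H](O[Si](C)(C)C(C)(C)C)CCC[C@H](O[Si](C)(C)C(C)(C)C)CCC[C@@H](O1)C[C@@H](OC1(C)C)CCCOC(=O)C(C)(C)C
A9 | alternative 3 | allenylboronic acid pinacol ester | C=C=CB1OC(C)(C)C(C)(C)O1
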